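**Plan**
1. Retrosynthesis: the side chain is cut at C13–C14 (Stille) and C12=C13 (iodo-Wittig); ring B is cut at C6–C7 and C5–C10 together (intramolecular [4+2]); the acyclic triene is cut at C1–C10 (B-alkyl Suzuki), at C8–C7/C8–C17 (double addition to a lactone carbonyl) and at C4–C3/C4–C18 (two enolate alkylations).
2. Enabling feature: ring B (C5–C6–C7–C8–C9–C10) carries the 6-oxygen homoallylic to the 8(17)-methylene. As its Δ8 isomer with silicon on C17 it is the cycloadduct of an (E)-alkenylborane C5=C6 (boron becomes the 6α-oxygen with retention) and a 2-(silylmethyl)diene C7=C8–C9=C10 tethered through C1–C4; protonation at C9 later moves the double bond to C8=C17.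
3. Forward: the C4 quaternary centre and the alkyne (C5, C6) come from methyl (S)-3-hydroxybutanoate; C8–C12 and C20 come from 2-acetylbutyrolactone, joined at C1–C10; one hydroboration/cycloaddition/oxidation operation then closes rings A and B; acetate, C9–H with the exocyclic alkene, and the (Z)-diene follow.
4. Stereochemistry: C4 from the chiral pool by two Fráter–Seebach alkylations; C5, C6 and C10 in the cycloaddition (E-dienophile, endo boron, relay from C4); C9 by axial protodesilylation; 12Z from a Z-selective iodo-olefination and a stereoretentive coupling.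

Key step: step 10

Remark: ring compounds are named on the labdane skeleton (ring A = C1–C5, C10; ring B = C5–C10; C17 on C8; C18 = 4α-CH3; C19 = 4β ester carbon; C20 = 10β-CH3; 5α-H throughout); reagents sold as solutions or stable solids are taken as purchased.

**Step 1**
Reactants: 1 methyl (S)-3-hydroxybutanoate; 2 iodomethane
Product: 3 methyl (2S,3S)-3-hydroxy-2-methylbutanoate
Conditions: LiN(iPr)2 (2.2 equiv), THF, −78 → −20 °C; MeI, DMPU, −78 → 0 °C
Reagents that add atoms: iodomethane, CI
Why: Fráter–Seebach alkylation, in which the lithium-chelated dianion is methylated on the face opposite the C3 methyl group, should give the anti (2S,3S) ester.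

**Step 2**
Reactants: 3 methyl (2S,3S)-3-hydroxy-2-methylbutanoate; 4 allyl bromide
Product: 5 methyl (2S)-2-[(1S)-1-hydroxyethyl]-2-methylpent-4-enoate
Conditions: LiN(iPr)2 (2.2 equiv), THF/DMPU, −78 → −10 °C; allyl bromide, −78 → 0 °C
Reagents that add atoms: allyl bromide, C=CCBr
Why: a second Fráter–Seebach alkylation of the same chelated dianion brings allyl bromide in from the same face, so the quaternary carbon (later C4) should form as the 2S isomer.

**Step 3**
Reactants: 5 methyl (2S)-2-[(1S)-1-hydroxyethyl]-2-methylpent-4-enoate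
Product: 6 methyl (2S)-2-acetyl-2-methylpent-4-enoate
Conditions: Dess–Martin periodinane, NaHCO3, CH2Cl2, rt
Reagents that add atoms: none
Why: Dess–Martin oxidation of the secondary alcohol under buffered conditions gives a β-keto ester whose α-carbon is quaternary and therefore cannot epimerise.

**Step 4**
Reactants: 6 methyl (2S)-2-acetyl-2-methylpent-4-enoate; 7 diethyl chlorophosphate; 8 chlorotrimethylsilane
Product: 11 methyl (2S)-2-methyl-2-[(trimethylsilyl)ethynyl]pent-4-enoate, via enol phosphate 9 (not isolated), via lithium acetylide 10 (not isolated)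
Conditions: LiN(iPr)2 (1.1 equiv), THF, −78 °C; ClP(O)(OEt)2, −78 °C → rt; LiN(iPr)2 (2.3 equiv), −78 °C → rt; Me3SiCl, −78 °C → rt
Reagents that add atoms: chlorotrimethylsilane, C[Si](C)(C)Cl
Why: kinetic enolisation of the methyl ketone and O-phosphorylation give the enol phosphate, which the amide base eliminates to the acetylide (no allene can form because the other α-carbon is quaternary) before C-silylation; reaction type: methyl ketone to alkyne by enol phosphate elimination.

**Step 5**
Reactants: 12 3-acetyloxolan-2-one (2-acetylbutyrolactone); 13 trifluoromethanesulfonic anhydride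
Product: 14 (1E)-1-(2-oxooxolan-3-ylidene)ethyl trifluoromethanesulfonate
Conditions: Tf2O, aq. Me4NOH, toluene, 0–5 °C
Reagents that add atoms: trifluoromethanesulfonic anhydride, O=S(=O)(OS(=O)(=O)C(F)(F)F)C(F)(F)F
Why: O-triflation of the non-chelated tetramethylammonium enolate, which prefers the dipole-minimised geometry with the enolate oxygen anti to the lactone carbonyl, should give the (E)-enol triflate; reaction type: stereoselective enol triflation of a β-keto ester.

**Step 6**
Reactants: 11 methyl (2S)-2-methyl-2-[(trimethylsilyl)ethynyl]pent-4-enoate; 14 (1E)-1-(2-oxooxolan-3-ylidene)ethyl trifluoromethanesulfonate; 15 9-borabicyclo[3.3.1]nonane (9-BBN)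
Product: 17 methyl (2S,6E)-2-methyl-6-(2-oxooxolan-3-ylidene)-2-[(trimethylsilyl)ethynyl]heptanoate, via B-alkyl-9-BBN 16 (not isolated)
Conditions: 9-BBN, THF, 0 °C → rt; then 14, PdCl2(dppf) (cat.), AsPh3, Cs2CO3, DMF/H2O, rt
Reagents that add atoms: enol triflate 14, C/C(OS(=O)(=O)C(F)(F)F)=C1\C(=O)OCC1
Why: 9-BBN hydroborates the terminal alkene at its CH2 end (the silylated alkyne is inert) and the B-alkyl Suzuki–Miyaura coupling replaces triflate with retention, so the tetrasubstituted C9=C10 alkene forms with C1 trans to the lactone carbonyl (C8).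

**Step 7**
Reactants: 17 methyl (2S,6E)-2-methyl-6-(2-oxooxolan-3-ylidene)-2-[(trimethylsilyl)ethynyl]heptanoate; 18 (trimethylsilyl)methylmagnesium chloride
Product: 20 methyl (2S,6E)-7-(2-hydroxyethyl)-2,6-dimethyl-2-[(trimethylsilyl)ethynyl]-8-[(trimethylsilyl)methyl]nona-6,8-dienoate, via bis(silylmethyl) carbinol 19 (not isolated)
Conditions: Me3SiCH2MgCl (3 equiv), CeCl3 (3 equiv), THF, −78 °C → rt; aq. NH4Cl; then SiO2, CH2Cl2, rt
Reagents that add atoms: (trimethylsilyl)methylmagnesium chloride, C[Si](C)(C)C[Mg]Cl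
Why: the organocerium reagent adds twice to the lactone carbonyl (ring opening frees O12) while the neopentyl, α-quaternary methyl ester should be spared, and silica-promoted Peterson elimination of the tertiary β-hydroxysilane gives the 2-(silylmethyl)diene; reaction type: ester-to-allylsilane conversion by double (silylmethyl) addition and Peterson olefination.

**Step 8**
Reactants: 20 methyl (2S,6E)-7-(2-hydroxyethyl)-2,6-dimethyl-2-[(trimethylsilyl)ethynyl]-8-[(trimethylsilyl)methyl]nona-6,8-dienoate; 21 tert-butylchlorodiphenylsilane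
Product: 22 methyl (2S,6E)-7-[2-(tert-butyldiphenylsilyloxy)ethyl]-2,6-dimethyl-2-[(trimethylsilyl)ethynyl]-8-[(trimethylsilyl)methyl]nona-6,8-dienoate
Conditions: TBDPSCl, imidazole, CH2Cl2, 0 °C → rt
Reagents that add atoms: tert-butylchlorodiphenylsilane, CC(C)(C)[Si](Cl)(c1ccccc1)c1ccccc1
Why: silylation of the only hydroxyl with an acid-stable silyl group that will survive the later protodesilylation.

**Step 9**
Reactants: 22 methyl (2S,6E)-7-[2-(tert-butyldiphenylsilyloxy)ethyl]-2,6-dimethyl-2-[(trimethylsilyl)ethynyl]-8-[(trimethylsilyl)methyl]nona-6,8-dienoate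
Product: 23 methyl (2S,6E)-7-[2-(tert-butyldiphenylsilyloxy)ethyl]-2-ethynyl-2,6-dimethyl-8-[(trimethylsilyl)methyl]nona-6,8-dienoate
Conditions: K2CO3 (cat.), MeOH, rt
Reagents that add atoms: none
Why: methanolysis of the C(sp)–Si bond frees the terminal alkyne while the allylic C(sp3)–Si bond, the silyl ether and the methyl ester are untouched.

**Step 10**
Reactants: 23 methyl (2S,6E)-7-[2-(tert-butyldiphenylsilyloxy)ethyl]-2-ethynyl-2,6-dimethyl-8-[(trimethylsilyl)methyl]nona-6,8-dienoate; 24 dicyclohexylborane; 25 hydrogen peroxide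
Product: 28 methyl 12-(tert-butyldiphenylsilyloxy)-6α-hydroxy-17-(trimethylsilyl)-13,14,15,16-tetranorlabd-8-en-19-oate, via (E)-alkenyl(dicyclohexyl)borane 26 (not isolated), via cycloadduct C6-borane 27 (not isolated)
Conditions: Cy2BH (1.05 equiv), THF, 0 °C → rt; then 50 °C; then 3 M NaOH, 30% H2O2, 0 °C → rt
Reagents that add atoms: hydrogen peroxide, OO
Why: Proposed new method: dicyclohexylborane should add syn and anti-Markovnikov to the terminal alkyne only, giving the (E)-alkenylborane 26, whose vacant boron p orbital lowers the dienophile LUMO so that a concerted, asynchronous intramolecular [4+2] cycloaddition with the tethered 2-(silylmethyl)diene forms C5–C10 and C6–C7 near room temperature; the closest known reaction types are the intermolecular Diels–Alder reaction of dialkyl(vinyl)boranes with dienes followed by oxidation and the thermal type 1 intramolecular Diels–Alder reaction of 1,7,9-decatrienes. Ring B is closed as the cyclohexene of the [4+2] event (both new bonds lie in it), and ring A is closed at the same moment by the C5–C10 bond through the four-carbon tether C1–C4 in the fused mode with the tether anti to the diene. C6 follows from the E geometry of 26 and suprafacial addition, and the C–B bond is oxidised with retention, so the 6-oxygen ends α, equatorial and trans to C4; the trans ring fusion (5α-H, 10β-CH3) follows from boron lying endo under the diene with the tether exo, while the E geometry of the C9=C10 bond keeps the tether outside and the C20 methyl inside. The absolute sense is relayed from C4: of the two chair-like tether arrangements, the one with the slimmer CO2Me axial and syn to the C20 methyl (CH3 equatorial) should be preferred over the one with two syn-axial methyl groups. The step needs chemoselective hydroboration, endo selectivity and diastereofacial control, which should be secured by the rate gap between a terminal alkyne and a 1,1-disubstituted alkene, by the boron–diene secondary interaction, and by the quaternary stereocenter next to the dienophile.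

**Step 11**
Reactants: 28 methyl 12-(tert-butyldiphenylsilyloxy)-6α-hydroxy-17-(trimethylsilyl)-13,14,15,16-tetranorlabd-8-en-19-oate; 29 acetic anhydride
Product: 30 methyl 6α-acetoxy-12-(tert-butyldiphenylsilyloxy)-17-(trimethylsilyl)-13,14,15,16-tetranorlabd-8-en-19-oate
Conditions: Ac2O, pyridine, DMAP (cat.), CH2Cl2, rt
Reagents that add atoms: acetic anhydride, CC(=O)OC(C)=O
Why: DMAP-catalysed acylation of the equatorial 6α-alcohol, with no stereocenter touched.

**Step 12**
Reactants: 30 methyl 6α-acetoxy-12-(tert-butyldiphenylsilyloxy)-17-(trimethylsilyl)-13,14,15,16-tetranorlabd-8-en-19-oate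
Product: 31 methyl 6α-acetoxy-12-(tert-butyldiphenylsilyloxy)-13,14,15,16-tetranorlabd-8(17)-en-19-oate
Conditions: CF3CO2H, CH2Cl2, −20 → 0 °C; aq. NaHCO3
Reagents that add atoms: none
Why: protodesilylation of the allylsilane (SE2′), in which the β-silicon effect directs the proton to C9, axial delivery on the α face anti to the axial C20 methyl should set 9α-H with the side chain equatorial, and loss of silicon from C17 places the double bond at C8=C17, while the silyl ether keeps O12 from adding to C8.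

**Step 13**
Reactants: 31 methyl 6α-acetoxy-12-(tert-butyldiphenylsilyloxy)-13,14,15,16-tetranorlabd-8(17)-en-19-oate
Product: 32 methyl 6α-acetoxy-12-hydroxy-13,14,15,16-tetranorlabd-8(17)-en-19-oate
Conditions: Bu4NF, AcOH, THF, rt
Reagents that add atoms: none
Why: buffered fluoride cleaves the silyl ether without touching acetate, methyl ester or alkene.

**Step 14**
Reactants: 32 methyl 6α-acetoxy-12-hydroxy-13,14,15,16-tetranorlabd-8(17)-en-19-oate
Product: 33 methyl 6α-acetoxy-12-oxo-13,14,15,16-tetranorlabd-8(17)-en-19-oate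
Conditions: Dess–Martin periodinane, NaHCO3, CH2Cl2, 0 °C → rt
Reagents that add atoms: none
Why: Dess–Martin oxidation of the primary alcohol gives the aldehyde, and C9 is β to the carbonyl so it cannot epimerise.

**Step 15**
Reactants: 33 methyl 6α-acetoxy-12-oxo-13,14,15,16-tetranorlabd-8(17)-en-19-oate; 34 ethyltriphenylphosphonium iodide; 35 iodine
Product: 36 methyl (12Z)-6α-acetoxy-13-iodo-14,15-dinorlabda-8(17),12-dien-19-oate
Conditions: EtPPh3I, n-BuLi, THF, rt; I2, −78 °C; NaN(SiMe3)2, −20 °C; then 33, −78 → −20 °C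
Reagents that add atoms: ethyltriphenylphosphonium iodide, CC[P+](c1ccccc1)(c1ccccc1)c1ccccc1.[I-]; iodine, II
Why: Stork–Zhao-type Wittig olefination with the α-iodo ylide, which under kinetic control places iodine cis to C11, should give the (Z)-vinyl iodide.

**Step 16**
Reactants: 36 methyl (12Z)-6α-acetoxy-13-iodo-14,15-dinorlabda-8(17),12-dien-19-oate; 37 tributyl(vinyl)stannane
Product: 38 methyl (12Z)-6α-acetoxylabda-8(17),12,14-trien-19-oate
Conditions: Pd2(dba)3 (cat.), AsPh3, DMF, rt → 45 °C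
Reagents that add atoms: tributyl(vinyl)stannane, C=C[Sn](CCCC)(CCCC)CCCC
Why: Stille coupling of the vinyl iodide with the vinylstannane under zerovalent palladium proceeds with retention, so the 12Z diene of the target should result.

**Compound list**
1 | methyl (S)-3-hydroxybutanoate | C[C@H](O)CC(=O)OC | starting material
2 | iodomethane | CI | starting material
3 | methyl (2S,3S)-3-hydroxy-2-methylbutanoate | C[C@H](O)[C@H](C)C(=O)OC | intermediate
4 | allyl bromide | C=CCBr | starting material
5 | methyl (2S)-2-[(1S)-1-hydroxyethyl]-2-methylpent-4-enoate | C[C@H](O)[C@](C)(CC=C)C(=O)OC | intermediate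
6 | methyl (2S)-2-acetyl-2-methylpent-4-enoate | CC(=O)[C@](C)(CC=C)C(=O)OC | intermediate
7 | diethyl chlorophosphate | CCOP(=O)(Cl)OCC | starting material
8 | chlorotrimethylsilane | C[Si](C)(C)Cl | starting material
9 | methyl (2S)-2-[1-(diethoxyphosphoryloxy)ethenyl]-2-methylpent-4-enoate | C=C(OP(=O)(OCC)OCC)[C@](C)(CC=C)C(=O)OC | intermediate (not isolated)
10 | lithium acetylide of methyl (2S)-2-ethynyl-2-methylpent-4-enoate | [Li+].[C-]#C[C@](C)(CC=C)C(=O)OC | intermediate (not isolated)
11 | methyl (2S)-2-methyl-2-[(trimethylsilyl)ethynyl]pent-4-enoate | C[Si](C)(C)C#C[C@](C)(CC=C)C(=O)OC | intermediate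
12 | 3-acetyloxolan-2-one | CC(=O)C1CCOC1=O | starting material
13 | trifluoromethanesulfonic anhydride | O=S(=O)(OS(=O)(=O)C(F)(F)F)C(F)(F)F | starting material
14 | (1E)-1-(2-oxooxolan-3-ylidene)ethyl trifluoromethanesulfonate | C/C(OS(=O)(=O)C(F)(F)F)=C1\C(=O)OCC1 | intermediate
15 | 9-borabicyclo[3.3.1]nonane | B1C2CCCC1CCC2 | starting material
16 | methyl (2S)-5-(9-borabicyclo[3.3.1]nonan-9-yl)-2-methyl-2-[(trimethylsilyl)ethynyl]pentanoate | C[Si](C)(C)C#C[C@](C)(CCCB1C2CCCC1CCC2)C(=O)OC | intermediate (not isolated)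
17 | methyl (2S,6E)-2-methyl-6-(2-oxooxolan-3-ylidene)-2-[(trimethylsilyl)ethynyl]heptanoate | C[Si](C)(C)C#C[C@](C)(CCC/C(C)=C1/C(=O)OCC1)C(=O)OC | intermediate
18 | (trimethylsilyl)methylmagnesium chloride | C[Si](C)(C)C[Mg]Cl | starting material
19 | methyl (2S,6E)-8-hydroxy-7-(2-hydroxyethyl)-2,6-dimethyl-9-(trimethylsilyl)-2-[(trimethylsilyl)ethynyl]-8-[(trimethylsilyl)methyl]non-6-enoate | C[Si](C)(C)C#C[C@](C)(CCC/C(C)=C(CCO)/C(O)(C[Si](C)(C)C)C[Si](C)(C)C)C(=O)OC | intermediate (not isolated)
20 | methyl (2S,6E)-7-(2-hydroxyethyl)-2,6-dimethyl-2-[(trimethylsilyl)ethynyl]-8-[(trimethylsilyl)methyl]nona-6,8-dienoate | C[Si](C)(C)C#C[C@](C)(CCC/C(C)=C(CCO)/C(=C)C[Si](C)(C)C)C(=O)OC | intermediate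
21 | tert-butylchlorodiphenylsilane | CC(C)(C)[Si](Cl)(c1ccccc1)c1ccccc1 | starting material
22 | methyl (2S,6E)-7-[2-(tert-butyldiphenylsilyloxy)ethyl]-2,6-dimethyl-2-[(trimethylsilyl)ethynyl]-8-[(trimethylsilyl)methyl]nona-6,8-dienoate | C[Si](C)(C)C#C[C@](C)(CCC/C(C)=C(CCO[Si](c1ccccc1)(c1ccccc1)C(C)(C)C)/C(=C)C[Si](C)(C)C)C(=O)OC | intermediate
23 | methyl (2S,6E)-7-[2-(tert-butyldiphenylsilyloxy)ethyl]-2-ethynyl-2,6-dimethyl-8-[(trimethylsilyl)methyl]nona-6,8-dienoate | C#C[C@](C)(CCC/C(C)=C(CCO[Si](c1ccccc1)(c1ccccc1)C(C)(C)C)/C(=C)C[Si](C)(C)C)C(=O)OC | intermediate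
24 | dicyclohexylborane | B(C1CCCCC1)C1CCCCC1 | starting material
25 | hydrogen peroxide | OO | starting material
26 | methyl (2S,6E)-7-[2-(tert-butyldiphenylsilyloxy)ethyl]-2-[(E)-2-(dicyclohexylboranyl)ethenyl]-2,6-dimethyl-8-[(trimethylsilyl)methyl]nona-6,8-dienoate | C1CCC(CC1)B(C1CCCCC1)/C=C/[C@](C)(CCC/C(C)=C(CCO[Si](c1ccccc1)(c1ccccc1)C(C)(C)C)/C(=C)C[Si](C)(C)C)C(=O)OC | intermediate (not isolated)
27 | methyl 12-(tert-butyldiphenylsilyloxy)-6α-(dicyclohexylboranyl)-17-(trimethylsilyl)-13,14,15,16-tetranorlabd-8-en-19-oate | CC(C)(C)[Si](c1ccccc1)(c1ccccc1)OCCC1=C(C[Si](C)(C)C)C[C@H](B(C3CCCCC3)C3CCCCC3)[C@@H]2[C@]1(C)CCC[C@]2(C)C(=O)OC | intermediate (not isolated)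
28 | methyl 12-(tert-butyldiphenylsilyloxy)-6α-hydroxy-17-(trimethylsilyl)-13,14,15,16-tetranorlabd-8-en-19-oate | CC(C)(C)[Si](c1ccccc1)(c1ccccc1)OCCC1=C(C[Si](C)(C)C)C[C@H](O)[C@@H]2[C@]1(C)CCC[C@]2(C)C(=O)OC | intermediate
29 | acetic anhydride | CC(=O)OC(C)=O | starting material
30 | methyl 6α-acetoxy-12-(tert-butyldiphenylsilyloxy)-17-(trimethylsilyl)-13,14,15,16-tetranorlabd-8-en-19-oate | CC(C)(C)[Si](c1ccccc1)(c1ccccc1)OCCC1=C(C[Si](C)(C)C)C[C@H](OC(C)=O)[C@@H]2[C@]1(C)CCC[C@]2(C)C(=O)OC | intermediate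
31 | methyl 6α-acetoxy-12-(tert-butyldiphenylsilyloxy)-13,14,15,16-tetranorlabd-8(17)-en-19-oate | CC(C)(C)[Si](c1ccccc1)(c1ccccc1)OCC[C@H]1C(=C)C[C@H](OC(C)=O)[C@@H]2[C@]1(C)CCC[C@]2(C)C(=O)OC | intermediate
32 | methyl 6α-acetoxy-12-hydroxy-13,14,15,16-tetranorlabd-8(17)-en-19-oate | OCC[C@H]1C(=C)C[C@H](OC(C)=O)[C@@H]2[C@]1(C)CCC[C@]2(C)C(=O)OC | intermediate
33 | methyl 6α-acetoxy-12-oxo-13,14,15,16-tetranorlabd-8(17)-en-19-oate | O=CC[C@H]1C(=C)C[C@H](OC(C)=O)[C@@H]2[C@]1(C)CCC[C@]2(C)C(=O)OC | intermediate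
34 | ethyltriphenylphosphonium iodide | CC[P+](c1ccccc1)(c1ccccc1)c1ccccc1.[I-] | starting material
35 | iodine | II | starting material
36 | methyl (12Z)-6α-acetoxy-13-iodo-14,15-dinorlabda-8(17),12-dien-19-oate | I/C(C)=C\C[C@H]1C(=C)C[C@H](OC(C)=O)[C@@H]2[C@]1(C)CCC[C@]2(C)C(=O)OC | intermediate
37 | tributyl(vinyl)stannane | C=C[Sn](CCCC)(CCCC)CCCC | starting material
38 | methyl (4S,5R,6S,9S,10R,12Z)-6-acetoxylabda-8(17),12,14-trien-19-oate | C=C/C(C)=C\C[C@H]1C(=C)C[C@H](OC(C)=O)[C@@H]2[C@]1(C)CCC[C@]2(C)C(=O)OC | target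

**Totals**
Total step count: 16. Longest linear sequence: 15 steps (steps 1–4 and 6–16); step 5 is a one-step side branch.

**Steps most likely to fail**

Step 10 (proposed new method). Hydroboration may not stop at the alkyne, cyclisation at the hindered C5–C10 bond may be slow, and endo/exo or facial selectivity may be poor. The fallback uses known chemistry, sets out from 23 and returns at 28. Hydroboration of the alkyne with pinacolborane and catalytic Cp2Zr(H)Cl would give the isolable methyl (2S,6E)-7-[2-(tert-butyldiphenylsilyloxy)ethyl]-2,6-dimethyl-2-[(E)-2-(4,4,5,5-tetramethyl-1,3,2-dioxaborolan-2-yl)ethenyl]-8-[(trimethylsilyl)methyl]nona-6,8-dienoate F1. A purely thermal intramolecular Diels–Alder reaction of this non-Lewis-acidic boronic ester (toluene, BHT, sealed tube, 150–170 °C) would give methyl 12-(tert-butyldiphenylsilyloxy)-6α-(4,4,5,5-tetramethyl-1,3,2-dioxaborolan-2-yl)-17-(trimethylsilyl)-13,14,15,16-tetranorlabd-8-en-19-oate F2, from which ring-fusion isomers would be separated. Oxidation with NaBO3·4H2O in THF/H2O would then give 28.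

Step 7. The reagent may attack the C19 ester, the second addition may stall at the enone, or acid on silica may cause side reactions of the tertiary allylic carbinol. The fallback sets out from 17 and returns at 22, adding one carbon at a time. Me(MeO)NH·HCl with AlMe3 would open the lactone to the hydroxy Weinreb amide methyl (2S,6E)-7-(2-hydroxyethyl)-8-[methoxy(methyl)amino]-2,6-dimethyl-8-oxo-2-[(trimethylsilyl)ethynyl]oct-6-enoate F3. TBDPSCl and imidazole would give its silyl ether F4. MeMgBr would add once to give the methyl ketone methyl (2S,6E)-7-[2-(tert-butyldiphenylsilyloxy)ethyl]-2,6-dimethyl-8-oxo-2-[(trimethylsilyl)ethynyl]non-6-enoate F5. Kinetic enolisation with KN(SiMe3)2 and trapping with PhNTf2 would give the dienyl triflate methyl (2S,6E)-7-[2-(tert-butyldiphenylsilyloxy)ethyl]-2,6-dimethyl-8-(trifluoromethanesulfonyloxy)-2-[(trimethylsilyl)ethynyl]nona-6,8-dienoate F6. Kumada coupling with Me3SiCH2MgCl and Pd(PPh3)4 would then give 22.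

Step 6. The olefin geometry may be lost (in the triflation of step 5 or during coupling), or transmetalation at the fully substituted triflate may be slow. The fallback sets out from 11 and returns at 20, fixing the geometry by a syn-carbometalation instead. Hydroboration with 9-BBN (through 16) and NaOH/H2O2 would give methyl (2S)-5-hydroxy-2-methyl-2-[(trimethylsilyl)ethynyl]pentanoate F7. An Appel reaction (I2, PPh3, imidazole) would give methyl (2S)-5-iodo-2-methyl-2-[(trimethylsilyl)ethynyl]pentanoate F8. Alkylation of dilithiated but-3-yn-1-ol (THF/DMPU, low temperature) would give methyl (2S)-9-hydroxy-2-methyl-2-[(trimethylsilyl)ethynyl]non-6-ynoate F9. Alkoxide-directed syn-carbomagnesiation with MeMgBr and catalytic Fe(acac)3, quenched with I2, would give methyl (2S,6E)-9-hydroxy-7-iodo-2,6-dimethyl-2-[(trimethylsilyl)ethynyl]non-6-enoate F10. Negishi coupling with [1-(trimethylsilylmethyl)vinyl]zinc bromide (from (2-bromoallyl)trimethylsilane, Mg, ZnBr2) and Pd(PPh3)4 would then give 20.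

**Further compounds**
F1 | step 10 | methyl (2S,6E)-7-[2-(tert-butyldiphenylsilyloxy)ethyl]-2,6-dimethyl-2-[(E)-2-(4,4,5,5-tetramethyl-1,3,2-dioxaborolan-2-yl)ethenyl]-8-[(trimethylsilyl)methyl]nona-6,8-dienoate | CC1(C)OB(/C=C/[C@](C)(CCC/C(C)=C(CCO[Si](c2ccccc2)(c2ccccc2)C(C)(C)C)/C(=C)C[Si](C)(C)C)C(=O)OC)OC1(C)C
F2 | step 10 | methyl 12-(tert-butyldiphenylsilyloxy)-6α-(4,4,5,5-tetramethyl-1,3,2-dioxaborolan-2-yl)-17-(trimethylsilyl)-13,14,15,16-tetranorlabd-8-en-19-oate | CC(C)(C)[Si](c1ccccc1)(c1ccccc1)OCCC1=C(C[Si](C)(C)C)C[C@H](B3OC(C)(C)C(C)(C)O3)[C@@H]2[C@]1(C)CCC[C@]2(C)C(=O)OC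
F3 | step 7 | methyl (2S,6E)-7-(2-hydroxyethyl)-8-[methoxy(methyl)amino]-2,6-dimethyl-8-oxo-2-[(trimethylsilyl)ethynyl]oct-6-enoate | C[Si](C)(C)C#C[C@](C)(CCC/C(C)=C(CCO)/C(=O)N(C)OC)C(=O)OC
F4 | step 7 | methyl (2S,6E)-7-[2-(tert-butyldiphenylsilyloxy)ethyl]-8-[methoxy(methyl)amino]-2,6-dimethyl-8-oxo-2-[(trimethylsilyl)ethynyl]oct-6-enoate | C[Si](C)(C)C#C[C@](C)(CCC/C(C)=C(CCO[Si](c1ccccc1)(c1ccccc1)C(C)(C)C)/C(=O)N(C)OC)C(=O)OC
F5 | step 7 | methyl (2S,6E)-7-[2-(tert-butyldiphenylsilyloxy)ethyl]-2,6-dimethyl-8-oxo-2-[(trimethylsilyl)ethynyl]non-6-enoate | C[Si](C)(C)C#C[C@](C)(CCC/C(C)=C(CCO[Si](c1ccccc1)(c1ccccc1)C(C)(C)C)/C(C)=O)C(=O)OC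
F6 | step 7 | methyl (2S,6E)-7-[2-(tert-butyldiphenylsilyloxy)ethyl]-2,6-dimethyl-8-(trifluoromethanesulfonyloxy)-2-[(trimethylsilyl)ethynyl]nona-6,8-dienoate | C[Si](C)(C)C#C[C@](C)(CCC/C(C)=C(CCO[Si](c1ccccc1)(c1ccccc1)C(C)(C)C)/C(=C)OS(=O)(=O)C(F)(F)F)C(=O)OC
F7 | step 6 | methyl (2S)-5-hydroxy-2-methyl-2-[(trimethylsilyl)ethynyl]pentanoate | C[Si](C)(C)C#C[C@](C)(CCCO)C(=O)OC
F8 | step 6 | methyl (2S)-5-iodo-2-methyl-2-[(trimethylsilyl)ethynyl]pentanoate | C[Si](C)(C)C#C[C@](C)(CCCI)C(=O)OC
F9 | step 6 | methyl (2S)-9-hydroxy-2-methyl-2-[(trimethylsilyl)ethynyl]non-6-ynoate | C[Si](C)(C)C#C[C@](C)(CCCC#CCCO)C(=O)OC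
F10 | step 6 | methyl (2S,6E)-9-hydroxy-7-iodo-2,6-dimethyl-2-[(trimethylsilyl)ethynyl]non-6-enoate | C[Si](C)(C)C#C[C@](C)(CCC/C(C)=C(/I)CCO)C(=O)OC
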